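How much target stands in the flask at the end of the run, and how close to saturation is the dissolved gas then?

- the target standing at 8.0 d, as a percentage of the starting material charged
- concentration of dissolved gas in solution at 8.0 d, in percent of saturation

starting material 0.10 M; gas phase 48 mM (held); time 8.0 d

    starting material + target → side product B (k1 = 1.2 M⁻¹ h⁻¹)
    gas phase ⇌ dissolved gas, rate k2*(csat - [dissolved gas]) (k2 = 0.36 h⁻¹, csat = 48 mM)
    dissolved gas → decomposed reagent (k3 = 0.019 h⁻¹)
    starting material + dissolved gas ⇌ target (K4 = 170 M⁻¹, k4 = 0.14 M⁻¹ h⁻¹)
    starting material → side product A (k5 = 0.0017 h⁻¹)

- percent here means starting material units held: one side product B counts as two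
- at the start none of the gas is dissolved
- run time (flask): 8.0 d

Two rates carry the first question. Target is made at 0.14 M⁻¹ h⁻¹ times starting material times dissolved gas, and it is used up at 1.2 M⁻¹ h⁻¹ times starting material times target. Starting material stands in both rates, so it cancels from their ratio as long as the way back from target is left aside, and the level where they balance then contains no time.

The reckoning here needs the dissolved gas first. It comes across at 0.36 h⁻¹ times its distance from saturation and decomposes at 0.019 h⁻¹ times its concentration, and the transfer coefficient is the larger of these two constants. Setting the two flows equal, and leaving aside the draw of target formation, gives 45.6 mM, or 95.0% of saturation. Setting the two target rates equal, with the way back left aside, gives 5.32 mM: this is the plateau of target, the level at which making and using balance, a quasi-steady state. Against the charge of 0.10 M, that is 5.32%.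

The forecast gives 5.1% and 94.7%, a target slightly below this reckoning, on the grounds that “its formation from dissolved gas is balanced by its fast reaction with starting material”.

The simulation gives 5.04% and 94.7%, so both forecast values hold. In the flask, starting material falls from 28.4% at 4.00 d to 7.51% at 8.00 d, while target goes from 5.14% to 5.04%, close to the plateau of 5.32%. The plateau belongs to this stretch of the run: at 80.0 d the flask holds 1.83% target. The reaction of starting material with target is what holds it there: the run without that reaction ends at 57.1% target. The neighbour flask charged with 0.040 M of starting material has the same plateau, which is 13.3% of its smaller charge, and that flask reads 12.0%.

(Its constants were chosen freely; no experiment stands behind them.)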